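**Plan**
- Cuts: the three O–Si bonds come off last. Before that come C2–C3 of ring C, then C3–C4 (acylation of diazomethane), then O1–CH2 (ether between a ring A phenol and a ring B benzyl alcohol), then the two aryl–prenyl bonds.
- Enabling feature: C2 is bonded to both O1 and C1' of ring B. In the ring-opened O1–CH2–ring B ether its C–H bonds are therefore doubly activated, and C3 lies next to the C4 carbonyl, where it can serve as a carbenoid carbon.
- Forward: rings A and B are bought as 2,4,6-trihydroxybenzaldehyde and 4-hydroxybenzaldehyde. Ring A receives its prenyl group by a Claisen–Cope relay from the oxygen that later becomes O1, which fixes the 6-prenyl rather than the 8-prenyl pattern.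
- The fragments are joined at O1–CH2 and the formyl group is taken to the diazomethyl ketone. Ring C, the only ring made, closes in the C–H insertion.
- Stereochemistry: the single centre C2 (S) comes from a chiral dirhodium carboxylate that selects one of the two enantiotopic benzylic hydrogens. Buffered, non-basic desilylation preserves it.

Key step: step 10

Abbreviations: prenyl = 3-methylbut-2-en-1-yl; TIPS = triisopropylsilyl. Flavanone numbering (O1, C2, C3, C4, C4a, C5–C8, C8a, primed atoms in ring B) is used for atoms that end up in the target.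

Catalyst: Rh2(PTTL)4 is taken as whichever antipode delivers the (2S) product. The sense of induction has to be checked on the first run.

**Step 1**
Reactants: 1 2,4,6-trihydroxybenzaldehyde
Product: 2 2-hydroxy-4,6-bis(triisopropylsilyloxy)benzaldehyde
Conditions: TIPSCl (2.1 equiv), imidazole, DMF, 0 °C to rt
Reagents that add atoms: triisopropylsilyl chloride, CC(C)[Si](Cl)(C(C)C)C(C)C
Why: Phenol silylation, in which the bulky chloride takes the two hydroxyls not held in the hydrogen bond to the formyl oxygen and leaves the chelated one, as in the usual 4,6-bis-protection of 2,4,6-trihydroxyaryl carbonyl compounds.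

**Step 2**
Reactants: 2 2-hydroxy-4,6-bis(triisopropylsilyloxy)benzaldehyde; 3 3-methylbut-2-en-1-ol (prenol)
Product: 4 2-(3-methylbut-2-enyloxy)-4,6-bis(triisopropylsilyloxy)benzaldehyde
Conditions: PPh3, DIAD, THF, 0 °C to rt
Reagents that add atoms: none
Why: Mitsunobu etherification works on chelated ortho-hydroxyaryl carbonyl compounds under neutral conditions that spare aryl silyl ethers, and a primary allylic alcohol reacts without allylic transposition.

**Step 3**
Reactants: 4 2-(3-methylbut-2-enyloxy)-4,6-bis(triisopropylsilyloxy)benzaldehyde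
Product: 7 6-hydroxy-3-prenyl-2,4-bis(triisopropylsilyloxy)benzaldehyde, via ortho-dienone 5 (not isolated), via para-dienone 6 (not isolated)
Conditions: PhNEt2, 200 °C
Reagents that add atoms: none
Why: Aromatic Claisen rearrangement to the free ortho carbon gives 5, whose crowded 1,1-dimethylallyl group moves on by a Cope rearrangement to the para carbon (a para-Claisen–Cope sequence known for 2-prenyloxy-4,6-dialkoxyaryl carbonyl compounds), and enolisation of 6 should give the phenol with a normal prenyl group between the two silyl ethers and para to the free hydroxyl.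

**Step 4**
Reactants: 8 4-hydroxybenzaldehyde; 9 prenyl bromide
Product: 10 4-hydroxy-3-prenylbenzaldehyde
Conditions: KOH, H2O, rt
Reagents that add atoms: none
Why: C-alkylation of a phenoxide in water, where hydrogen bonding to the oxygen diverts part of the attack to the ortho carbon, is a known preparation of this aldehyde, and the O-prenyl ether expected beside it is removed by chromatography.

**Step 5**
Reactants: 10 4-hydroxy-3-prenylbenzaldehyde
Product: 11 3-prenyl-4-(triisopropylsilyloxy)benzaldehyde
Conditions: TIPSCl, imidazole, DMF, rt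
Reagents that add atoms: triisopropylsilyl chloride, CC(C)[Si](Cl)(C(C)C)C(C)C
Why: Standard phenol silylation, chosen so that one fluoride step later clears all three ethers and so that the electron-releasing para oxygen makes the future benzylic C–H bonds hydridic.

**Step 6**
Reactants: 11 3-prenyl-4-(triisopropylsilyloxy)benzaldehyde
Product: 12 [3-prenyl-4-(triisopropylsilyloxy)phenyl]methanol
Conditions: NaBH4, MeOH–THF, 0 °C
Reagents that add atoms: none
Why: Borohydride reduction of an aromatic aldehyde touches neither the trisubstituted alkene nor the aryl silyl ether at this temperature.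

**Step 7**
Reactants: 7 6-hydroxy-3-prenyl-2,4-bis(triisopropylsilyloxy)benzaldehyde; 12 [3-prenyl-4-(triisopropylsilyloxy)phenyl]methanol
Product: 13 3-prenyl-6-{[3-prenyl-4-(triisopropylsilyloxy)phenyl]methoxy}-2,4-bis(triisopropylsilyloxy)benzaldehyde
Conditions: PPh3, DIAD, THF, 0 °C to rt
Reagents that add atoms: none
Why: Mitsunobu etherification avoids both the labile para-silyloxybenzyl halide and base-induced silyl loss, and because the only free hydroxyl of 7 is the one para to the prenyl group, that oxygen becomes O1.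

**Step 8**
Reactants: 13 3-prenyl-6-{[3-prenyl-4-(triisopropylsilyloxy)phenyl]methoxy}-2,4-bis(triisopropylsilyloxy)benzaldehyde
Product: 14 3-prenyl-6-{[3-prenyl-4-(triisopropylsilyloxy)phenyl]methoxy}-2,4-bis(triisopropylsilyloxy)benzoic acid
Conditions: NaClO2, NaH2PO4, 2-methyl-2-butene (large excess), t-BuOH–THF–H2O, 0 °C to rt
Reagents that add atoms: sodium chlorite NaClO2, [Na+].[O-]Cl=O
Why: Pinnick oxidation at about pH 4 converts hindered, electron-rich aromatic aldehydes to acids, and the excess 2-methyl-2-butene takes up HOCl before it can reach the prenyl groups or the one free ring A position.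

**Step 9**
Reactants: 14 3-prenyl-6-{[3-prenyl-4-(triisopropylsilyloxy)phenyl]methoxy}-2,4-bis(triisopropylsilyloxy)benzoic acid
Product: 16 2-diazo-1-(3-prenyl-6-{[3-prenyl-4-(triisopropylsilyloxy)phenyl]methoxy}-2,4-bis(triisopropylsilyloxy)phenyl)ethanone, via aroyl chloride 15 (not isolated)
Conditions: Me2C=C(Cl)NMe2, CH2Cl2, 0 °C; then CH2N2, Et3N, Et2O, 0 °C
Reagents that add atoms: diazomethane, C=[N+]=[N-]; 1-chloro-N,N,2-trimethylprop-1-en-1-amine, CC(C)=C(Cl)N(C)C (chlorine of 15)
Why: The chloroenamine forms the aroyl chloride without releasing HCl, which protects the prenyl groups and the acid-labile benzyl ether, and acylation of diazomethane (first stage of the Arndt–Eistert sequence) with Et3N as acid trap gives the diazomethyl ketone, an aroyl chloride having no α-hydrogen from which a ketene could form.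

**Step 10**
Reactants: 16 2-diazo-1-(3-prenyl-6-{[3-prenyl-4-(triisopropylsilyloxy)phenyl]methoxy}-2,4-bis(triisopropylsilyloxy)phenyl)ethanone
Product: 17 (2S)-6,3'-diprenyl-5,7,4'-tris(triisopropylsilyloxy)flavanone
Conditions: Rh2(PTTL)4 (dirhodium tetrakis[N-phthaloyl-tert-leucinate], 1 mol%, antipode chosen to give the 2S configuration), CH2Cl2, 0 °C, 16 added slowly by syringe pump at high dilution
Reagents that add atoms: none
Why: The divalent rhodium dimer expels N2 from 16, and the electrophilic carbenoid at C3 inserts into one O1–CH2 C–H bond through a concerted, asynchronous three-centre transition state with hydride-transfer character, forming C2–C3. The closest known reaction type is the chiral dirhodium carboxylate-catalysed intramolecular C–H insertion of ortho-alkoxyaryl diazoketones to 2-substituted chroman-4-ones, and the same catalyst family is known to tell apart the enantiotopic hydrogens of aryl benzyl ethers in the related dihydrobenzofuran closure. Ring C closes as a six-membered ring by formal 1,6-insertion, because the 1,5-position is the ether oxygen and carries no hydrogen. C2 is set by the catalyst alone, whose phthalimido walls around the carbenoid should let only one of the two enantiotopic benzylic hydrogens reach C3. The step needs insertion to beat oxonium ylide formation with 1,2-benzyl shift, cyclopropanation of the prenyl groups and attack on the O5 protecting group; here O1 is a weak donor because it is conjugated with the acylated ring A, the para-silyloxy group of ring B makes the benzylic C–H hydridic, the ring A prenyl group is meta to the acyl group and cannot reach C3, the ring B prenyl group could react only through a ring of eleven or more members, and the bulky O5 silyl ether offers no activated C–H bond. Slow addition at high dilution suppresses bimolecular cyclopropanation and carbene dimerisation.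

**Step 11**
Reactants: 17 (2S)-6,3'-diprenyl-5,7,4'-tris(triisopropylsilyloxy)flavanone
Product: 18 (2S)-5,7,4'-trihydroxy-6,3'-diprenylflavanone
Conditions: HF·pyridine, pyridine, THF, 0 °C to rt
Reagents that add atoms: none
Why: Fluoride-driven cleavage of aryl silyl ethers under weakly acidic buffering never generates a free phenoxide, so the retro-oxa-Michael ring opening that racemises C2 of 5-hydroxyflavanones is avoided and the prenyl groups are not protonated.

**Compound list**
1 | 2,4,6-trihydroxybenzaldehyde | O=Cc1c(O)cc(O)cc1O | starting material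
2 | 2-hydroxy-4,6-bis(triisopropylsilyloxy)benzaldehyde | O=Cc1c(O)cc(O[Si](C(C)C)(C(C)C)C(C)C)cc1O[Si](C(C)C)(C(C)C)C(C)C | intermediate
3 | 3-methylbut-2-en-1-ol (prenol) | CC(C)=CCO | starting material
4 | 2-(3-methylbut-2-enyloxy)-4,6-bis(triisopropylsilyloxy)benzaldehyde | O=Cc1c(OCC=C(C)C)cc(O[Si](C(C)C)(C(C)C)C(C)C)cc1O[Si](C(C)C)(C(C)C)C(C)C | intermediate
5 | ortho-dienone, 5-(2-methylbut-3-en-2-yl)-6-oxo-2,4-bis(triisopropylsilyloxy)cyclohexa-1,3-diene-1-carbaldehyde (racemic, not isolated) | O=CC1=C(O[Si](C(C)C)(C(C)C)C(C)C)C=C(O[Si](C(C)C)(C(C)C)C(C)C)C(C(C)(C)C=C)C1=O | intermediate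
6 | para-dienone, 6-oxo-3-prenyl-2,4-bis(triisopropylsilyloxy)cyclohexa-1,4-diene-1-carbaldehyde (racemic, not isolated) | O=CC1=C(O[Si](C(C)C)(C(C)C)C(C)C)C(CC=C(C)C)C(O[Si](C(C)C)(C(C)C)C(C)C)=CC1=O | intermediate
7 | 6-hydroxy-3-prenyl-2,4-bis(triisopropylsilyloxy)benzaldehyde | O=Cc1c(O)cc(O[Si](C(C)C)(C(C)C)C(C)C)c(CC=C(C)C)c1O[Si](C(C)C)(C(C)C)C(C)C | intermediate
8 | 4-hydroxybenzaldehyde | O=Cc1ccc(O)cc1 | starting material
9 | prenyl bromide | CC(C)=CCBr | starting material
10 | 4-hydroxy-3-prenylbenzaldehyde | O=Cc1ccc(O)c(CC=C(C)C)c1 | intermediate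
11 | 3-prenyl-4-(triisopropylsilyloxy)benzaldehyde | O=Cc1ccc(O[Si](C(C)C)(C(C)C)C(C)C)c(CC=C(C)C)c1 | intermediate
12 | [3-prenyl-4-(triisopropylsilyloxy)phenyl]methanol | OCc1ccc(O[Si](C(C)C)(C(C)C)C(C)C)c(CC=C(C)C)c1 | intermediate
13 | 3-prenyl-6-{[3-prenyl-4-(triisopropylsilyloxy)phenyl]methoxy}-2,4-bis(triisopropylsilyloxy)benzaldehyde | O=Cc1c(OCc2ccc(O[Si](C(C)C)(C(C)C)C(C)C)c(CC=C(C)C)c2)cc(O[Si](C(C)C)(C(C)C)C(C)C)c(CC=C(C)C)c1O[Si](C(C)C)(C(C)C)C(C)C | intermediate
14 | the corresponding benzoic acid | OC(=O)c1c(OCc2ccc(O[Si](C(C)C)(C(C)C)C(C)C)c(CC=C(C)C)c2)cc(O[Si](C(C)C)(C(C)C)C(C)C)c(CC=C(C)C)c1O[Si](C(C)C)(C(C)C)C(C)C | intermediate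
15 | the corresponding aroyl chloride (not isolated) | ClC(=O)c1c(OCc2ccc(O[Si](C(C)C)(C(C)C)C(C)C)c(CC=C(C)C)c2)cc(O[Si](C(C)C)(C(C)C)C(C)C)c(CC=C(C)C)c1O[Si](C(C)C)(C(C)C)C(C)C | intermediate
16 | 2-diazo-1-(3-prenyl-6-{[3-prenyl-4-(triisopropylsilyloxy)phenyl]methoxy}-2,4-bis(triisopropylsilyloxy)phenyl)ethanone | [N-]=[N+]=CC(=O)c1c(OCc2ccc(O[Si](C(C)C)(C(C)C)C(C)C)c(CC=C(C)C)c2)cc(O[Si](C(C)C)(C(C)C)C(C)C)c(CC=C(C)C)c1O[Si](C(C)C)(C(C)C)C(C)C | intermediate
17 | (2S)-6,3'-diprenyl-5,7,4'-tris(triisopropylsilyloxy)flavanone | CC(C)=CCc1cc([C@@H]2CC(=O)c3c(cc(O[Si](C(C)C)(C(C)C)C(C)C)c(CC=C(C)C)c3O[Si](C(C)C)(C(C)C)C(C)C)O2)ccc1O[Si](C(C)C)(C(C)C)C(C)C | intermediate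
18 | (2S)-5,7,4'-trihydroxy-6,3'-diprenylflavanone | CC(C)=CCc1cc([C@@H]2CC(=O)c3c(cc(O)c(CC=C(C)C)c3O)O2)ccc1O | target

**Step count**
Total steps: 11.
Longest linear sequence: 8 steps (1 → 2 → 4 → 7 → 13 → 14 → 16 → 17 → 18). The ring B branch 8 → 10 → 11 → 12 → 13 → 18 is equally long.

**Steps most likely to fail**

**Step 10.**
- Risk: a carbenoid stabilised only by one acyl group is very reactive. Discrimination between the two enantiotopic benzylic hydrogens may therefore be weak, and part of the carbenoid may be drained by attack of O1 followed by benzyl shift.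
- Fallback: the source of chirality moves from C–H selection to ketone-face selection. It sets out from 16, which is cyclised with achiral Rh2(OAc)4 in CH2Cl2 to the racemic flavanone tris-silyl ether F1.
- A kinetic resolution by Noyori asymmetric transfer hydrogenation follows, using RuCl[(R,R)-TsDPEN](p-cymene) and HCO2H–Et3N in EtOAc at rt. It should reduce the (2R)-ketone to the cis-(2R,4R)-flavan-4-ol F2 and leave the (2S)-ketone untouched.
- Chromatographic separation of ketone from alcohol brings the route back at 17.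

**Step 3.**
- Risk: the Cope stage has to deliver the prenyl group to a carbon lying between two bulky silyl ethers. It may stall, in which case enolisation at the ortho-dienone stage would fix a reverse-prenyl group at the wrong carbon.
- Fallback: direct C-alkylation replaces the sigmatropic relay, setting out from 1 and 9. C-prenylation of the acylphloroglucinol phenoxide (KOH, H2O–MeOH, 0 °C) should give 2,4,6-trihydroxy-3-prenylbenzaldehyde F3.
- The hydroxyl para to the formyl group, the only one that can never chelate, is silylated with one equivalent of TIPSCl and imidazole to give 2,6-dihydroxy-3-prenyl-4-(triisopropylsilyloxy)benzaldehyde F4.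
- Mitsunobu reaction with 12 at the less hindered ortho hydroxyl (flanked by hydrogen, not by prenyl) gives the mono-ether F5.
- TIPSOTf and 2,6-lutidine in CH2Cl2 then silylate the remaining hydroxyl between the prenyl and formyl groups, and the route is rejoined at 13.

**Step 9.**
- Risk: the hindered, very electron-rich aroyl chloride may ionise and shed the acid-labile benzyl group. Traces of acid may also protonate the diazoketone and trigger closure onto O1 with loss of the benzyl cation.
- Fallback: the acid and the acid chloride are avoided altogether, setting out from 13. Addition of MeMgBr (THF, −78 °C to 0 °C) gives the racemic 1-arylethanol F6.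
- Dess–Martin periodinane buffered with NaHCO3 gives the methyl ketone F7.
- Regitz-type detrifluoroacetylative diazo transfer follows. LiN(SiMe3)2 and CF3CO2CH2CF3 in THF at −78 °C give the trifluoroacetyl ketone F8, which is treated crude with MsN3, Et3N and H2O in MeCN at rt. This returns the route at 16.

**Further compounds**
F1 | step 10 | racemic 6,3'-diprenyl-5,7,4'-tris(triisopropylsilyloxy)flavanone | CC(C)=CCc1cc(C2CC(=O)c3c(cc(O[Si](C(C)C)(C(C)C)C(C)C)c(CC=C(C)C)c3O[Si](C(C)C)(C(C)C)C(C)C)O2)ccc1O[Si](C(C)C)(C(C)C)C(C)C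
F2 | step 10 | cis-(2R,4R)-6,3'-diprenyl-5,7,4'-tris(triisopropylsilyloxy)flavan-4-ol | CC(C)=CCc1cc([C@H]2C[C@@H](O)c3c(cc(O[Si](C(C)C)(C(C)C)C(C)C)c(CC=C(C)C)c3O[Si](C(C)C)(C(C)C)C(C)C)O2)ccc1O[Si](C(C)C)(C(C)C)C(C)C
F3 | step 3 | 2,4,6-trihydroxy-3-prenylbenzaldehyde | O=Cc1c(O)cc(O)c(CC=C(C)C)c1O
F4 | step 3 | 2,6-dihydroxy-3-prenyl-4-(triisopropylsilyloxy)benzaldehyde | O=Cc1c(O)cc(O[Si](C(C)C)(C(C)C)C(C)C)c(CC=C(C)C)c1O
F5 | step 3 | 2-hydroxy-3-prenyl-6-{[3-prenyl-4-(triisopropylsilyloxy)phenyl]methoxy}-4-(triisopropylsilyloxy)benzaldehyde | O=Cc1c(OCc2ccc(O[Si](C(C)C)(C(C)C)C(C)C)c(CC=C(C)C)c2)cc(O[Si](C(C)C)(C(C)C)C(C)C)c(CC=C(C)C)c1O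
F6 | step 9 | racemic 1-(3-prenyl-6-{[3-prenyl-4-(triisopropylsilyloxy)phenyl]methoxy}-2,4-bis(triisopropylsilyloxy)phenyl)ethanol | CC(O)c1c(OCc2ccc(O[Si](C(C)C)(C(C)C)C(C)C)c(CC=C(C)C)c2)cc(O[Si](C(C)C)(C(C)C)C(C)C)c(CC=C(C)C)c1O[Si](C(C)C)(C(C)C)C(C)C
F7 | step 9 | 1-(3-prenyl-6-{[3-prenyl-4-(triisopropylsilyloxy)phenyl]methoxy}-2,4-bis(triisopropylsilyloxy)phenyl)ethanone | CC(=O)c1c(OCc2ccc(O[Si](C(C)C)(C(C)C)C(C)C)c(CC=C(C)C)c2)cc(O[Si](C(C)C)(C(C)C)C(C)C)c(CC=C(C)C)c1O[Si](C(C)C)(C(C)C)C(C)C
F8 | step 9 | 4,4,4-trifluoro-1-(3-prenyl-6-{[3-prenyl-4-(triisopropylsilyloxy)phenyl]methoxy}-2,4-bis(triisopropylsilyloxy)phenyl)butane-1,3-dione | O=C(CC(=O)C(F)(F)F)c1c(OCc2ccc(O[Si](C(C)C)(C(C)C)C(C)C)c(CC=C(C)C)c2)cc(O[Si](C(C)C)(C(C)C)C(C)C)c(CC=C(C)C)c1O[Si](C(C)C)(C(C)C)C(C)C
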